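A one-step world turns each X lost into a G gained, and the eta run refuses that.

| setting | eta | flask |
|---|---|---|
| X | 1.6 M | 1.6 M |
| J | 1.6 M | 1.60 M |
| L | 0.16 M | 0.320 M |
| remark | run made earlier |  |
| time |  | 15 h |

eta run (percent of the X charged)

| time / h | G / % | X / % |
|---|---|---|
| 0.250 | 0.5 | 98.8 |
| 0.417 | 0.6 | 98.0 |
| 0.833 | 1.2 | 96.2 |
| 1.50 | 3.6 | 94.0 |
| 3.00 | 8.3 | 87.4 |

(standard deviation of a reading: 0.3 percentage points)

- as a solid, counted per litre of solution: X
- what was read earlier has a scatter of 0.3 percentage points, one standard deviation
- at the start none of X is in solution
- no earlier run changes the charge of L; that part of a forecast is a guess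

By 3.00 h the solid X has lost 12.6%, but G reads 8.3%, so I take the gap to be X in solution, which nobody read. The fall of the solid runs nearly straight, so at the early end I treat dissolution as a zero-order feed of 0.0672 M h⁻¹. The late end is plain: with the solid gone, the feed ends. One time joins the two ends, the charge of X over the feed, the clearing time 23.8 h. In the asked flask this is longer than 15 h, so I expect solid at the end and about 63.0% of the charge fed into solution. That is my ceiling for G, but the readings do not show how J lasts, and no earlier run changes the charge of L, so its effect is a guess.

1. G at 15 h, in percent of the X charged
2. the change that raises the amount of G at 15 h, in percent of the X charged most ("none" if none brings more than 2 percentage points) (violet / teal / red / none)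
3. amount of G at 15 h, in percent of the X charged, after red

- violet: doubling the amount of J, all else as stated
- teal: doubling the dissolution coefficient of X, all else as stated
- red: doubling the solubility of X, all else as stated

The forecast gives 62%, names red as the best change, and gives 92% after it, on the ground that “dissolution limits the rate”.

The flask gives 34.9%, and the best change is violet, worth 17 percentage points, against 14 points for red, which brings 49.4%.

    J → E (k = 0.00135 min⁻¹)
    D + J → G (k = 0.0143 L mol⁻¹ min⁻¹)
    J + L → Q (k = 0.152 L mol⁻¹ min⁻¹)
    X ⇌ D, rate k4*(cs4 - [D]) while solid is left; crystals form when [D] > cs4 (solubility = 0.410 M, k = 0.00302 min⁻¹)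
    J → Z (k = 2.61 × 10⁻⁵ min⁻¹)

In the asked flask, X has lost 49.2% at 15.0 h, less than the ceiling, and 50.8% still stands as solid, as the clearing time said. G holds 34.9% of the charge and D 14.3%, while J is down to 4.92% of its own charge. A neighbouring flask differs in one setting, 0.40 M of X. At the same feed its clearing time is 5.95 h, shorter than 15 h, and at 15.0 h this neighbouring flask reads X 0% and G 97.5% of its charge.

The runs were computed for substances that don't exist; scatter was added.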